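The dihydropyran ring is cut at C3–C4 and O1–C2 of the chroman, which leads back to an ortho-quinone methide (exocyclic CH2, C4a, C8a and the oxygen ortho to the benzoyl group) and a 2-methylprop-1-enyl boronate. One hetero-Diels–Alder step should close this ring: the gem-dimethyl carbon C2 takes the oxygen, the boron-bearing carbon C3 takes the CH2 group, and a pinene-derived iminodiacetate ligand on boron sets the C3 configuration. Boron is a stand-in for the C3 hydroxyl and is oxidised with retention afterwards. The precursor is the Mannich base of a mono-silylated 3-prenyl-2,4,6-trihydroxybenzophenone, which releases the quinone methide on heating.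

Key step: step 6

Assumption: the isopinocampheyl ligand is taken as whichever enantiomer leaves open the alkene face that leads to (R)-C3.

Step 1
Reactants: 1 2,4,6-trihydroxybenzophenone; 2 prenyl bromide (1-bromo-3-methylbut-2-ene)
Product: 3 2,4,6-trihydroxy-3-(3-methylbut-2-en-1-yl)benzophenone
Conditions: 2 (0.9 equiv), DBU (1.1 equiv), THF, 0 °C to rt
Reagents that add atoms: none
Why: C-alkylation of the delocalised phloroglucinol phenoxide at a ring carbon between two oxygens (C-prenylation of an acylphloroglucinol); keeping 2 limiting should hold back the second prenylation.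

Step 2
Reactants: 3 2,4,6-trihydroxy-3-(3-methylbut-2-en-1-yl)benzophenone
Product: 4 4-(tert-butyldimethylsilyloxy)-2,6-dihydroxy-3-(3-methylbut-2-en-1-yl)benzophenone
Conditions: TBSCl (1.05 equiv), imidazole (2.2 equiv), DMF, 0 °C
Reagents that add atoms: tert-butyldimethylsilyl chloride (TBSCl), CC(C)(C)[Si](C)(C)Cl
Why: O-silylation of a phenol; the hydroxyl para to the benzoyl group is the most acidic and the only one that does not flank the chelating carbonyl group, so it should be silylated first.

Step 3
Reactants: 4 4-(tert-butyldimethylsilyloxy)-2,6-dihydroxy-3-(3-methylbut-2-en-1-yl)benzophenone; 5 N,N-dimethylmethyleneiminium iodide (Eschenmoser's salt)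
Product: 6 4-(tert-butyldimethylsilyloxy)-3-[(dimethylamino)methyl]-2,6-dihydroxy-5-(3-methylbut-2-en-1-yl)benzophenone
Conditions: 5 (1.1 equiv), Et3N (1.2 equiv), CH2Cl2, 0 °C to rt
Reagents that add atoms: none
Why: Mannich aminomethylation (electrophilic aromatic substitution by the iminium ion) at the only unsubstituted ring carbon, which lies ortho and para to free hydroxyl groups.

Step 4
Reactants: 7 isopinocampheylamine; 8 bromoacetic acid
Product: 9 N-(2,6,6-trimethylbicyclo[3.1.1]heptan-3-yl)iminodiacetic acid
Conditions: 8 (2.2 equiv), NaOH (4.5 equiv), H2O, 0 to 70 °C; then HCl to pH 2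
Reagents that add atoms: none
Why: twofold SN2 N-alkylation of a primary amine with bromoacetate gives the N-substituted iminodiacetic acid; the stereocentres of the pinane skeleton are not touched.

Step 5
Reactants: 9 N-(2,6,6-trimethylbicyclo[3.1.1]heptan-3-yl)iminodiacetic acid; 10 (2-methylprop-1-en-1-yl)boronic acid
Product: 11 2-(2-methylprop-1-en-1-yl)-6-(2,6,6-trimethylbicyclo[3.1.1]heptan-3-yl)-1,3,6,2-dioxazaborocane-4,8-dione (N→B cage)
Conditions: toluene/DMSO (10:1), reflux, Dean–Stark trap
Reagents that add atoms: none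
Why: dehydrative complexation of a boronic acid with an iminodiacetic acid, as in the making of MIDA boronates, driven by removal of water.

Step 6
Reactants: 6 4-(tert-butyldimethylsilyloxy)-3-[(dimethylamino)methyl]-2,6-dihydroxy-5-(3-methylbut-2-en-1-yl)benzophenone; 11 the 2-methylprop-1-enyl boronate of ligand 9, in the enantiomeric series that gives (3R)-13
Product: 13 (3R)-8-benzoyl-5-(tert-butyldimethylsilyloxy)-7-hydroxy-2,2-dimethyl-6-(3-methylbut-2-en-1-yl)chroman-3-yl boronate of ligand 9, via ortho-quinone methide 12 (not isolated)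
Conditions: 11 (2.5 equiv), MeCN (0.05 M in 6), 80 °C, slow argon stream
Reagents that add atoms: none
Why: Proposed new method: heating 6 should expel dimethylamine and give the ortho-quinone methide 12, whose exocyclic CH2 is attacked by the boron-bearing alkene carbon of 11 while its carbonyl oxygen bonds to the CMe2 carbon, an asynchronous inverse-electron-demand hetero-Diels–Alder reaction that forms the C4–C3 and O1–C2 bonds of the chroman together. The closest known reaction types are the [4+2] cycloadditions of ortho-quinone methides with trisubstituted alkenes and the electrophilic additions to alkenyl boronates with tetracoordinate boron, in which the C–B bond stabilises positive charge at the neighbouring carbon. The dihydropyran ring is closed by [4+2] cycloaddition (in the stepwise limit, C–C bond formation followed by six-membered capture of the tertiary cation by the phenoxide oxygen). The only new stereocentre, C3, depends solely on which alkene face meets the CH2 group, because neither C4 nor C2 is stereogenic and endo or exo approach gives the same product; the isopinocampheyl group on nitrogen is expected to screen one face, by analogy with the diastereoselective epoxidation of alkenyl boronates of this ligand. Orientation is secured by the gem-dimethyl terminus and the boron substituent acting in the same sense, the choice between the two phenolic oxygens by the silyl ether on the oxygen para to the benzoyl group, and competition from the prenyl alkene and from self-condensation by the excess of 11.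

Step 7
Reactants: 13 the (3R)-chroman-3-yl boronate of ligand 9
Product: 16 [(3R)-3,5,7-trihydroxy-2,2-dimethyl-6-(3-methylbut-2-en-1-yl)-3,4-dihydro-2H-chromen-8-yl](phenyl)methanone (CNP0386847.1), via boronic acid 14 (not isolated), via silyl ether 15 (not isolated)
Conditions: H2O2 (30% aq, 1.2 equiv), NaOH (1 M aq, 6 equiv), THF/MeOH, 0 °C then rt; then HCl to pH 4
Reagents that add atoms: hydrogen peroxide, OO
Why: hydroxide should open the B–N cage to the boronate, hydroperoxide oxidises it by 1,2-shift of C3 from boron to oxygen with retention of configuration (boronate oxidation), and hydroxide then cleaves the silyl ether of the acidic phenol.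

Compound list
1 | 2,4,6-trihydroxybenzophenone | O=C(c1ccccc1)c1c(O)cc(O)cc1O | starting material
2 | prenyl bromide (1-bromo-3-methylbut-2-ene) | CC(C)=CCBr | starting material
3 | 2,4,6-trihydroxy-3-(3-methylbut-2-en-1-yl)benzophenone | O=C(c1ccccc1)c1c(O)cc(O)c(CC=C(C)C)c1O | intermediate
4 | 4-(tert-butyldimethylsilyloxy)-2,6-dihydroxy-3-(3-methylbut-2-en-1-yl)benzophenone | O=C(c1ccccc1)c1c(O)cc(O[Si](C)(C)C(C)(C)C)c(CC=C(C)C)c1O | intermediate
5 | N,N-dimethylmethyleneiminium iodide (Eschenmoser's salt) | C=[N+](C)C.[I-] | starting material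
6 | 4-(tert-butyldimethylsilyloxy)-3-[(dimethylamino)methyl]-2,6-dihydroxy-5-(3-methylbut-2-en-1-yl)benzophenone | O=C(c1ccccc1)c1c(O)c(CN(C)C)c(O[Si](C)(C)C(C)(C)C)c(CC=C(C)C)c1O | intermediate
7 | isopinocampheylamine (2,6,6-trimethylbicyclo[3.1.1]heptan-3-amine; one enantiomer, the isopinocampheyl group drawn without its configuration here and in 9, 11, 13 and F5) | CC1C(N)CC2CC1C2(C)C | starting material
8 | bromoacetic acid | OC(=O)CBr | starting material
9 | N-(2,6,6-trimethylbicyclo[3.1.1]heptan-3-yl)iminodiacetic acid | CC1C(N(CC(=O)O)CC(=O)O)CC2CC1C2(C)C | intermediate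
10 | (2-methylprop-1-en-1-yl)boronic acid | CC(C)=CB(O)O | starting material
11 | 2-(2-methylprop-1-en-1-yl)-6-(2,6,6-trimethylbicyclo[3.1.1]heptan-3-yl)-1,3,6,2-dioxazaborocane-4,8-dione | CC(C)=C[B-]12OC(=O)C[N+]1(CC(=O)O2)C1CC2CC(C1C)C2(C)C | intermediate
12 | 2-benzoyl-5-(tert-butyldimethylsilyloxy)-3-hydroxy-4-(3-methylbut-2-en-1-yl)-6-methylidenecyclohexa-2,4-dien-1-one (ortho-quinone methide) | O=C(c1ccccc1)C1=C(O)C(CC=C(C)C)=C(O[Si](C)(C)C(C)(C)C)C(=C)C1=O | intermediate
13 | (3R)-8-benzoyl-5-(tert-butyldimethylsilyloxy)-7-hydroxy-2,2-dimethyl-6-(3-methylbut-2-en-1-yl)chroman-3-yl boronate of ligand 9 | CC(C)=CCc1c(O[Si](C)(C)C(C)(C)C)c2c(c(C(=O)c3ccccc3)c1O)OC(C)(C)[C@H]([B-]45OC(=O)C[N+]4(CC(=O)O5)C4CC5CC(C4C)C5(C)C)C2 | intermediate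
14 | [(3R)-8-benzoyl-5-(tert-butyldimethylsilyloxy)-7-hydroxy-2,2-dimethyl-6-(3-methylbut-2-en-1-yl)-3,4-dihydro-2H-chromen-3-yl]boronic acid | CC(C)=CCc1c(O[Si](C)(C)C(C)(C)C)c2c(c(C(=O)c3ccccc3)c1O)OC(C)(C)[C@H](B(O)O)C2 | intermediate
15 | [(3R)-5-(tert-butyldimethylsilyloxy)-3,7-dihydroxy-2,2-dimethyl-6-(3-methylbut-2-en-1-yl)-3,4-dihydro-2H-chromen-8-yl](phenyl)methanone | CC(C)=CCc1c(O[Si](C)(C)C(C)(C)C)c2c(c(C(=O)c3ccccc3)c1O)OC(C)(C)[C@H](O)C2 | intermediate
16 | [(3R)-3,5,7-trihydroxy-2,2-dimethyl-6-(3-methylbut-2-en-1-yl)-3,4-dihydro-2H-chromen-8-yl](phenyl)methanone (CNP0386847.1) | CC(C)=CCc1c(O)c2c(c(C(=O)c3ccccc3)c1O)OC(C)(C)[C@H](O)C2 | target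

Total step count: 7. Longest linear sequence: 5 (steps 1, 2, 3, 6, 7); steps 4 and 5 make the boronate in a side branch.

Steps most likely to fail

Step 6. The quinone methide may be consumed by the prenyl alkene of a second molecule, by re-addition of the amine or by oligomerisation before the hindered boronate adds, and the two alkene faces may not be told apart well at 80 °C. The fallback builds the hydroxylated ring by the known epoxide route. It sets out from 3, which is C-prenylated a second time (2, DBU, THF) to 2,4,6-trihydroxy-3,5-bis(3-methylbut-2-en-1-yl)benzophenone F1. Silylation of the hydroxyl para to the benzoyl group (TBSCl, imidazole, DMF) gives the symmetric 4-(tert-butyldimethylsilyloxy)-2,6-dihydroxy-3,5-bis(3-methylbut-2-en-1-yl)benzophenone F2. Shi epoxidation of one of the two equivalent prenyl groups (D-fructose-derived Shi ketone, KHSO5, K2CO3 buffer, MeCN/dimethoxymethane/H2O, 0 °C, stopped at partial conversion) should give, by the spiro transition-state model, 4-(tert-butyldimethylsilyloxy)-3-{[(2R)-3,3-dimethyloxiran-2-yl]methyl}-2,6-dihydroxy-5-(3-methylbut-2-en-1-yl)benzophenone F3. Acid-catalysed 6-endo opening at the tertiary epoxide carbon by the neighbouring hydroxyl (camphorsulfonic acid cat., CH2Cl2, 0 °C) comes back to the route at 15, which is desilylated to 16 with NaOH as in the last stage of step 7.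

Step 7. The hydroxyboronate carries the aryloxide anti-periplanar to the C–B bond, so ring-opening beta-elimination to a prenyl phenol may compete with the 1,2-shift, and alkaline peroxide may degrade the electron-rich phenoxide. The fallback avoids both the hydroxide ate complex and peroxide. It sets out from 13, which is transesterified with pinacol (pinacol, NaHCO3, MeOH, 45 °C, conditions that should also methanolyse the aryl silyl ether) to [(3R)-5,7-dihydroxy-2,2-dimethyl-6-(3-methylbut-2-en-1-yl)-3-(4,4,5,5-tetramethyl-1,3,2-dioxaborolan-2-yl)-3,4-dihydro-2H-chromen-8-yl](phenyl)methanone F4. Oxidation of the tricoordinate boronate with anhydrous trimethylamine N-oxide (THF, 60 °C, aqueous work-up), again with retention, comes back to the route at 16.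

Step 4. The second N-alkylation of the hindered secondary amine may stall in water while bromoacetate is lost to hydrolysis. The fallback sets out from 7, which is alkylated in an organic solvent with benzyl bromoacetate (2.2 equiv, K2CO3, MeCN, 60 °C) to dibenzyl N-(2,6,6-trimethylbicyclo[3.1.1]heptan-3-yl)iminodiacetate F5. Hydrogenolysis of the benzyl esters (H2, 10% Pd/C, MeOH, rt) comes back to the route at 9.

Further compounds
F1 | step 6 | 2,4,6-trihydroxy-3,5-bis(3-methylbut-2-en-1-yl)benzophenone | O=C(c1ccccc1)c1c(O)c(CC=C(C)C)c(O)c(CC=C(C)C)c1O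
F2 | step 6 | 4-(tert-butyldimethylsilyloxy)-2,6-dihydroxy-3,5-bis(3-methylbut-2-en-1-yl)benzophenone | O=C(c1ccccc1)c1c(O)c(CC=C(C)C)c(O[Si](C)(C)C(C)(C)C)c(CC=C(C)C)c1O
F3 | step 6 | 4-(tert-butyldimethylsilyloxy)-3-{[(2R)-3,3-dimethyloxiran-2-yl]methyl}-2,6-dihydroxy-5-(3-methylbut-2-en-1-yl)benzophenone | O=C(c1ccccc1)c1c(O)c(C[C@H]2OC2(C)C)c(O[Si](C)(C)C(C)(C)C)c(CC=C(C)C)c1O
F4 | step 7 | [(3R)-5,7-dihydroxy-2,2-dimethyl-6-(3-methylbut-2-en-1-yl)-3-(4,4,5,5-tetramethyl-1,3,2-dioxaborolan-2-yl)-3,4-dihydro-2H-chromen-8-yl](phenyl)methanone | CC(C)=CCc1c(O)c2c(c(C(=O)c3ccccc3)c1O)OC(C)(C)[C@H](B4OC(C)(C)C(C)(C)O4)C2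
F5 | step 4 | dibenzyl N-(2,6,6-trimethylbicyclo[3.1.1]heptan-3-yl)iminodiacetate | CC1C(N(CC(=O)OCc3ccccc3)CC(=O)OCc3ccccc3)CC2CC1C2(C)C
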